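**Retrosynthetic overview**

1. Target ⇒ late acylation of O8 with silyl-protected 2-(hydroxymethyl)acrylic acid and global desilylation; the C11=C13 methylene from α-methylenation of a C7 acetic ester; C4=O, 5α-H and 6α-OH from a C5=C6 alkene (α-epoxide, isomerisation to the Δ4-6α-ol, hydroboration–oxidation, oxidation); the acetic ester from C7 alkylation of the dienolate of a 10-methyl-Δ5-octalin-8-one.
2. Key disconnection: ring B of that enone is opened across C9–C10 to a 2-methylene-4-(ring A cyclohexenyl)oxetane; forward, a formal [3,3] (Claisen) ring expansion breaks C6–O, forms C9–C10 and makes C10 quaternary.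
3. Feature on which the plan rests: quaternary C10 sits in ring B between C5 and C9, with oxygen-bearing C8 one carbon further on, so ring B holds an allyl unit C6–C5=C10 tied through an oxygen on C6 to a C8=C9 enol ether, with C7 as the second C6–C8 link.
4. The oxetane comes from the ring A enal (C6 = CHO) by reagent-controlled 2-bromoallylboration and copper-catalysed 4-exo O-vinylation; the enal comes from 2-methylcyclohexane-1,3-dione (iodo enone, CBS reduction, silylation, formylation).
5. Ring order: ring A is bought, the oxetane is built on it, ring B is closed last by the ring expansion; the side-chain acid comes from ethyl 2-(hydroxymethyl)acrylate.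

Key step: step 7

Remark: eudesmane numbering is used throughout (ring A = C1–C5 and C10, ring B = C5–C10, β = the face of the C10 methyl); C6 of the oxetane is set for the matched case, although complete ionisation in step 7 would let both C6 epimers converge on 14.

**Route**

Step 1
Reactants: 1 2-methylcyclohexane-1,3-dione
Product: 2 3-iodo-2-methylcyclohex-2-en-1-one
Conditions: PPh3, I2, Et3N, MeCN, rt to reflux
Reagents that add atoms: iodine, II
Why: The vinylogous acid is activated on oxygen by iodotriphenylphosphonium iodide formed in the flask and iodide displaces the phosphine oxide by addition–elimination, the standard conversion of a 1,3-dione into a 3-halo enone; no stereocentre is formed.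

Step 2
Reactants: 2 3-iodo-2-methylcyclohex-2-en-1-one
Product: 3 (R)-3-iodo-2-methylcyclohex-2-en-1-ol
Conditions: (S)-Me-CBS oxazaborolidine [(3aS)-1-methyl-3,3-diphenylhexahydropyrrolo[1,2-c][1,3,2]oxazaborole] (20 mol%), BH3·SMe2, THF, −20 °C; MeOH, then H2O
Reagents that add atoms: none
Why: Corey–Bakshi–Shibata reduction, in which the catalyst binds the ketone with the α-methyl vinyl iodide arm as the large group and delivers hydride to one face, should give the R carbinol (future C1) without touching the vinyl iodide.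

Step 3
Reactants: 3 (R)-3-iodo-2-methylcyclohex-2-en-1-ol
Product: 4 (R)-tert-butyl[(3-iodo-2-methylcyclohex-2-en-1-yl)oxy]dimethylsilane
Conditions: TBSCl, imidazole, DMF, rt
Reagents that add atoms: tert-butyldimethylsilyl chloride, CC(C)(C)[Si](C)(C)Cl
Why: Standard silylation of a secondary allylic alcohol; the stereocentre is not involved.

Step 4
Reactants: 4 (R)-tert-butyl[(3-iodo-2-methylcyclohex-2-en-1-yl)oxy]dimethylsilane
Product: 7 (R)-3-(tert-butyldimethylsilyloxy)-2-methylcyclohex-1-ene-1-carbaldehyde, via vinyllithium 5 (not isolated), via lithium hemiaminal alkoxide 6 (not isolated)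
Conditions: t-BuLi (2.1 equiv), Et2O, −78 °C; DMF, −78 to 0 °C; H2O
Reagents that add atoms: N,N-dimethylformamide, CN(C)C=O
Why: Iodine–lithium exchange gives the vinyllithium without moving the alkene, formylation with DMF gives a tetrahedral adduct that collapses to the enal on aqueous work-up, and the silyl ether and C1 are untouched.

Step 5
Reactants: 7 (R)-3-(tert-butyldimethylsilyloxy)-2-methylcyclohex-1-ene-1-carbaldehyde; 8 propadiene (allene)
Product: 11 (S)-3-bromo-1-[(R)-3-(tert-butyldimethylsilyloxy)-2-methylcyclohex-1-en-1-yl]but-3-en-1-ol, via 2-bromoallylborane 9 (not isolated), via borinate ester 10 (not isolated)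
Conditions: (−)-Ipc2BBr [from (+)-α-pinene], 8, Et2O, −78 to 0 °C; then 7, −78 °C; HOCH2CH2NH2, rt
Reagents that add atoms: (−)-B-bromodiisopinocampheylborane, BrB([C@@H]1C[C@@H]2C[C@H]([C@H]1C)C2(C)C)[C@@H]1C[C@@H]2C[C@H]([C@H]1C)C2(C)C
Why: Bromoboration of allene gives the 2-bromoallylborane, which adds to the aldehyde through a chair six-membered transition state (Brown-type allylboration), and the (+)-α-pinene-derived reagent attacks the Si face, so the 6S carbinol is set under reagent control with little influence from remote C1.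

Step 6
Reactants: 11 (S)-3-bromo-1-[(R)-3-(tert-butyldimethylsilyloxy)-2-methylcyclohex-1-en-1-yl]but-3-en-1-ol
Product: 12 (S)-2-methylene-4-[(R)-3-(tert-butyldimethylsilyloxy)-2-methylcyclohex-1-en-1-yl]oxetane
Conditions: CuI (10 mol%), 1,10-phenanthroline (20 mol%), Cs2CO3, MeCN, 80 °C
Reagents that add atoms: none
Why: Copper-catalysed intramolecular Ullmann-type O-vinylation of a γ-bromohomoallylic alcohol is known to close the four-membered ring in the 4-exo mode to a 2-methyleneoxetane, the basic medium protects the acid-sensitive enol ether, and C6 keeps its configuration because its C–O bond is not broken.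

Step 7
Reactants: 12 (S)-2-methylene-4-[(R)-3-(tert-butyldimethylsilyloxy)-2-methylcyclohex-1-en-1-yl]oxetane
Product: 14 1β-(tert-butyldimethylsilyloxy)-10β-methyl-Δ5-octalin-8-one [(8R,8aR)-8-(tert-butyldimethylsilyloxy)-8a-methyl-3,5,6,7,8,8a-hexahydronaphthalen-2(1H)-one], via aluminate allyl cation ion pair 13 (not isolated)
Conditions: MeAl(OC6H2-4-Br-2,6-tBu2)2 (2 equiv, from Me3Al and 4-bromo-2,6-di-tert-butylphenol), CH2Cl2, −78 to −40 °C; aq. potassium sodium tartrate
Reagents that add atoms: none
Why: Proposed new method: the aluminium Lewis acid binds the oxetane oxygen and strain-assisted heterolysis of the allylic C6–O bond gives contact ion pair 13 (aluminium enolate at C8 with nucleophilic C9, allyl cation C6–C5–C10), which collapses at C10 to form C9–C10, a formal [3,3] Claisen shift run deliberately as a dissociative process because in the flat four-membered ring the exocyclic C8=C9 π bond is orthogonal to the C6–O σ bond and C9 lies more than 4 Å from C10, so a synchronous bicyclic transition state cannot be reached. The closest known reactions are the organoaluminium-promoted Claisen rearrangement of allyl vinyl ethers (including the ring expansion of 2-methylene-6-vinyltetrahydropyrans to cyclooctenones), the Petasis–Ferrier rearrangement, in which an aluminium reagent cleaves the ring C–O bond of a cyclic enol ether to a cation–enolate pair that recombines through carbon, and the Lewis-acid ring expansion of 2-vinyloxetanes by ionisation and reclosure at the far allyl terminus. Ring B closes by 6-(enolexo)-endo-trig attack of enolate carbon C9 on cation terminus C10, a four-to-six ring expansion; attack at C6 would give a strained cyclobutanone and aluminium on oxygen blocks O-recombination. The new quaternary stereocentre C10 is controlled by the C1 silyl ether, which sits pseudoaxial on the β face (allylic strain with the C10 methyl) so that C9 bonds to the α face and the methyl becomes β, and the 6S configuration reinforces this because the departing oxygen, and with it the tethered enolate, lies on that same α face in the rotamer with C7 syn to C10 (suprafacial, matched). The step needs C–C collapse at C10 to beat proton loss from C7 (which would give the conjugated dienone), hydride shift from C1 and capture of the cation; low temperature, the non-basic and non-nucleophilic bulky phenoxide ligands, the pseudoequatorial C1–H (poorly aligned for migration) and reversible ionisation, which lets the unproductive rotamer return to 12, are what should secure it.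

Step 8
Reactants: 14 1β-(tert-butyldimethylsilyloxy)-10β-methyl-Δ5-octalin-8-one; 15 methyl bromoacetate
Product: 17 methyl 2-[1β-(tert-butyldimethylsilyloxy)-10β-methyl-8-oxo-Δ5-octalin-7α-yl]acetate, via lithium dienolate 16 (not isolated)
Conditions: LiN(iPr)2 (1.1 equiv), THF, −78 °C; then 15, −78 to −40 °C
Reagents that add atoms: none
Why: Kinetic deprotonation at doubly activated C7 (α to C8=O and allylic to C5=C6, whereas C9 is neopentyl) gives the extended dienolate, which is alkylated at its α-carbon C7 (deconjugative α-alkylation) with axial entry of the bromoacetate, so the 7α epimer is expected to prevail and is corrected in step 9.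

Step 9
Reactants: 17 methyl 2-[1β-(tert-butyldimethylsilyloxy)-10β-methyl-8-oxo-Δ5-octalin-7α-yl]acetate
Product: 19 methyl 2-[1β-(tert-butyldimethylsilyloxy)-10β-methyl-8-oxo-Δ5-octalin-7β-yl]acetate, via lithium dienolate 18 (not isolated)
Conditions: LiN(SiMe3)2 (0.95 equiv), THF, −78 to 0 °C; AcOH, −78 °C
Reagents that add atoms: none
Why: The extended dienolate is re-formed under equilibrating conditions (the amide is too weak to enolise the ester) and kinetic α-protonation at low temperature (deconjugative protonation) delivers hydrogen axially on the α face, which places the side chain equatorial (7β, also the more stable epimer) and keeps the alkene at C5=C6.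

Step 10
Reactants: 19 methyl 2-[1β-(tert-butyldimethylsilyloxy)-10β-methyl-8-oxo-Δ5-octalin-7β-yl]acetate
Product: 20 methyl 2-[1β-(tert-butyldimethylsilyloxy)-8α-hydroxy-10β-methyl-Δ5-octalin-7β-yl]acetate
Conditions: SmI2 (2.5 equiv), H2O, THF, 0 °C; pH 7 buffer
Reagents that add atoms: none
Why: Single-electron ketone reduction with SmI2–H2O proceeds through a ketyl and a protonated carbanion and should give the thermodynamically preferred equatorial 8α-alcohol (the axial epimer would be 1,3-diaxial to the C10 methyl), trans to the C7 side chain, while the methyl ester and the isolated alkene are not reduced and the trans hydroxy ester should not lactonise under neutral work-up.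

Step 11
Reactants: 20 methyl 2-[1β-(tert-butyldimethylsilyloxy)-8α-hydroxy-10β-methyl-Δ5-octalin-7β-yl]acetate
Product: 21 methyl 2-[1β-(tert-butyldimethylsilyloxy)-10β-methyl-8α-(triethylsilyloxy)-Δ5-octalin-7β-yl]acetate
Conditions: Et3SiOTf, 2,6-lutidine, CH2Cl2, −78 °C
Reagents that add atoms: triethylsilyl trifluoromethanesulfonate, CC[Si](CC)(CC)OS(=O)(=O)C(F)(F)F
Why: Silylation with the triflate at low temperature caps O8 before it can lactonise onto the ester and gives it a silyl group that can later be removed in the presence of the TBS ethers.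

Step 12
Reactants: 21 methyl 2-[1β-(tert-butyldimethylsilyloxy)-10β-methyl-8α-(triethylsilyloxy)-Δ5-octalin-7β-yl]acetate
Product: 22 methyl 2-[1β-(tert-butyldimethylsilyloxy)-5α,6α-epoxy-10β-methyl-8α-(triethylsilyloxy)decalin-7β-yl]acetate
Conditions: mCPBA, NaHCO3, CH2Cl2, 0 °C
Reagents that add atoms: 3-chloroperoxybenzoic acid, OOC(=O)c1cccc(Cl)c1
Why: Prilezhaev epoxidation of the only alkene should occur on the α face, anti to the axial C10 methyl and to the 7β side chain, as with Δ5-steroids, which sets the C6 oxygen α.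

Step 13
Reactants: 22 methyl 2-[1β-(tert-butyldimethylsilyloxy)-5α,6α-epoxy-10β-methyl-8α-(triethylsilyloxy)decalin-7β-yl]acetate
Product: 23 methyl 2-[1β-(tert-butyldimethylsilyloxy)-6α-hydroxy-10β-methyl-8α-(triethylsilyloxy)-Δ4-octalin-7β-yl]acetate
Conditions: Et2Al(NC9H18) [diethylaluminium 2,2,6,6-tetramethylpiperidide, from lithium 2,2,6,6-tetramethylpiperidide and Et2AlCl], PhMe, 0 °C to rt; aq. potassium sodium tartrate
Reagents that add atoms: none
Why: Aluminium amide-mediated isomerisation of a trisubstituted epoxide to an allylic alcohol (syn β-elimination through a cyclic transition state) breaks the tertiary C5–O bond and removes a proton from C4, the only hydrogen-bearing carbon on C5, so the C6–O bond and its α configuration are kept and the alkene moves to C4=C5.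

Step 14
Reactants: 23 methyl 2-[1β-(tert-butyldimethylsilyloxy)-6α-hydroxy-10β-methyl-8α-(triethylsilyloxy)-Δ4-octalin-7β-yl]acetate
Product: 24 methyl 2-[1β,6α-bis(tert-butyldimethylsilyloxy)-10β-methyl-8α-(triethylsilyloxy)-Δ4-octalin-7β-yl]acetate
Conditions: t-BuMe2SiOTf, 2,6-lutidine, CH2Cl2, 0 °C
Reagents that add atoms: tert-butyldimethylsilyl trifluoromethanesulfonate, CC(C)(C)[Si](C)(C)OS(=O)(=O)C(F)(F)F
Why: Silylation of the hindered allylic alcohol with the reactive triflate protects O6 until the last step and distinguishes it from O8.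

Step 15
Reactants: 24 methyl 2-[1β,6α-bis(tert-butyldimethylsilyloxy)-10β-methyl-8α-(triethylsilyloxy)-Δ4-octalin-7β-yl]acetate
Product: 26 methyl 2-[1β,6α-bis(tert-butyldimethylsilyloxy)-4α-hydroxy-10β-methyl-8α-(triethylsilyloxy)-5αH-decalin-7β-yl]acetate, via alkylborane 25 (not isolated)
Conditions: BH3·THF, THF, 0 °C to rt; then 30% H2O2, aq. NaOAc, 0 °C to rt
Reagents that add atoms: hydrogen peroxide, OO
Why: Hydroboration–oxidation adds boron to C4 and hydrogen to C5 in a syn fashion from the α face, anti to the C10 methyl (as with Δ4-steroids), which sets the trans ring fusion (5α-H) and gives the 4α-alcohol with retention, while the allylic silyloxy group reinforces boron placement at the distal carbon and the buffered peroxide spares the ester.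

Step 16
Reactants: 26 methyl 2-[1β,6α-bis(tert-butyldimethylsilyloxy)-4α-hydroxy-10β-methyl-8α-(triethylsilyloxy)-5αH-decalin-7β-yl]acetate
Product: 30 methyl 2-[1β,6α-bis(tert-butyldimethylsilyloxy)-4α-hydroxy-10β-methyl-8α-(triethylsilyloxy)-5αH-decalin-7β-yl]acrylate, via dilithio alkoxide enolate 27 (not isolated), via Mannich base 28 (not isolated), via methiodide 29 (not isolated)
Conditions: LiN(iPr)2 (2.5 equiv), THF, −78 °C; Me2N=CH2+ I−, −78 °C to rt; aq. NaHCO3; MeI, MeOH, rt; DBU, CH2Cl2, rt
Reagents that add atoms: N,N-dimethylmethyleneiminium iodide (Eschenmoser's salt), C=[N+](C)C.[I-]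
Why: The ester is the only enolisable carbonyl (the C4 hydroxyl is carried as its lithium alkoxide), so its enolate undergoes a Mannich reaction with the iminium salt, and N-methylation followed by Hofmann-type β-elimination gives the α-methylene ester without touching C7.

Step 17
Reactants: 30 methyl 2-[1β,6α-bis(tert-butyldimethylsilyloxy)-4α-hydroxy-10β-methyl-8α-(triethylsilyloxy)-5αH-decalin-7β-yl]acrylate
Product: 31 methyl 2-[1β,6α-bis(tert-butyldimethylsilyloxy)-10β-methyl-4-oxo-8α-(triethylsilyloxy)-5αH-decalin-7β-yl]acrylate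
Conditions: Dess–Martin periodinane, NaHCO3, CH2Cl2, rt
Reagents that add atoms: none
Why: Dess–Martin oxidation of the only free hydroxyl gives the C4 ketone under buffered conditions that should not eliminate the β-silyloxy group at C6, and the trans-fused 5α-H is the stable configuration next to the new ketone.

Step 18
Reactants: 31 methyl 2-[1β,6α-bis(tert-butyldimethylsilyloxy)-10β-methyl-4-oxo-8α-(triethylsilyloxy)-5αH-decalin-7β-yl]acrylate
Product: 32 methyl 2-[1β,6α-bis(tert-butyldimethylsilyloxy)-8α-hydroxy-10β-methyl-4-oxo-5αH-decalin-7β-yl]acrylate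
Conditions: PPTS (cat.), MeOH/CH2Cl2, 0 °C
Reagents that add atoms: none
Why: Mild acid-catalysed methanolysis removes the triethylsilyl ether much faster than the two hindered secondary TBS ethers, which frees O8 alone, and the conjugated methyl ester is too poor an acceptor to lactonise under these conditions.

Step 19
Reactants: 33 ethyl 2-(hydroxymethyl)acrylate
Product: 34 ethyl 2-[(tert-butyldimethylsilyloxy)methyl]acrylate
Conditions: TBSCl, imidazole, CH2Cl2, 0 °C to rt
Reagents that add atoms: tert-butyldimethylsilyl chloride, CC(C)(C)[Si](C)(C)Cl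
Why: Standard silylation of the primary allylic alcohol protects it during ester hydrolysis and coupling.

Step 20
Reactants: 34 ethyl 2-[(tert-butyldimethylsilyloxy)methyl]acrylate
Product: 35 2-[(tert-butyldimethylsilyloxy)methyl]acrylic acid
Conditions: LiOH, THF/H2O, 0 °C to rt; aq. HCl to pH 3
Reagents that add atoms: lithium hydroxide, [Li+].[OH-]
Why: Saponification of the ethyl ester by acyl–oxygen cleavage gives the acid, and the silyl ether survives brief cold acidification.

Step 21
Reactants: 32 methyl 2-[1β,6α-bis(tert-butyldimethylsilyloxy)-8α-hydroxy-10β-methyl-4-oxo-5αH-decalin-7β-yl]acrylate; 35 2-[(tert-butyldimethylsilyloxy)methyl]acrylic acid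
Product: 37 tris(tert-butyldimethylsilyl) ether of the target (silyl groups on O1 and O6 and on the side-chain hydroxyl), via mixed anhydride 36 (not isolated)
Conditions: 35, 2,4,6-Cl3C6H2COCl, Et3N, THF, rt; then 32, DMAP, PhMe, rt
Reagents that add atoms: none
Why: Yamaguchi esterification activates the acid as a mixed anhydride and DMAP transfers the acyl group to the equatorial 8α-hydroxyl, the only free hydroxyl, with retention at C8.

Step 22
Reactants: 37 tris(tert-butyldimethylsilyl) ether of the target
Product: 38 CNP0144895.1 (target)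
Conditions: HF·pyridine, pyridine, THF, 0 °C to rt
Reagents that add atoms: none
Why: Buffered fluoride desilylation removes all three TBS groups under weakly acidic conditions that should avoid acyl migration, oxa-Michael addition to the acrylates and retro-aldol or dehydration of the β-hydroxy ketone.

**Compound list**

1 | 2-methylcyclohexane-1,3-dione | CC1C(=O)CCCC1=O | starting material
2 | 3-iodo-2-methylcyclohex-2-en-1-one | CC1=C(I)CCCC1=O | intermediate
3 | (R)-3-iodo-2-methylcyclohex-2-en-1-ol | IC1=C(C)[C@H](O)CCC1 | intermediate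
4 | (R)-tert-butyl[(3-iodo-2-methylcyclohex-2-en-1-yl)oxy]dimethylsilane | IC1=C(C)[C@H](O[Si](C)(C)C(C)(C)C)CCC1 | intermediate
5 | [(R)-3-(tert-butyldimethylsilyloxy)-2-methylcyclohex-1-en-1-yl]lithium (not isolated) | [Li]C1=C(C)[C@H](O[Si](C)(C)C(C)(C)C)CCC1 | intermediate
6 | lithium (dimethylamino)[(R)-3-(tert-butyldimethylsilyloxy)-2-methylcyclohex-1-en-1-yl]methanolate, carbinol centre unassigned (not isolated) | [Li]OC(N(C)C)C1=C(C)[C@H](O[Si](C)(C)C(C)(C)C)CCC1 | intermediate
7 | (R)-3-(tert-butyldimethylsilyloxy)-2-methylcyclohex-1-ene-1-carbaldehyde (ring A enal, CHO = C6) | O=CC1=C(C)[C@H](O[Si](C)(C)C(C)(C)C)CCC1 | intermediate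
8 | propadiene (allene) | C=C=C | starting material
9 | B-(2-bromoallyl)diisopinocampheylborane, Ipc groups from (+)-α-pinene (not isolated) | C=C(Br)CB([C@@H]1C[C@@H]2C[C@H]([C@H]1C)C2(C)C)[C@@H]1C[C@@H]2C[C@H]([C@H]1C)C2(C)C | intermediate
10 | diisopinocampheylborinate ester of 11 (not isolated) | C=C(Br)C[C@H](OB([C@@H]1C[C@@H]2C[C@H]([C@H]1C)C2(C)C)[C@@H]1C[C@@H]2C[C@H]([C@H]1C)C2(C)C)C1=C(C)[C@H](O[Si](C)(C)C(C)(C)C)CCC1 | intermediate
11 | (S)-3-bromo-1-[(R)-3-(tert-butyldimethylsilyloxy)-2-methylcyclohex-1-en-1-yl]but-3-en-1-ol | C=C(Br)C[C@H](O)C1=C(C)[C@H](O[Si](C)(C)C(C)(C)C)CCC1 | intermediate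
12 | (S)-2-methylene-4-[(R)-3-(tert-butyldimethylsilyloxy)-2-methylcyclohex-1-en-1-yl]oxetane | C=C1C[C@H](O1)C2=C(C)[C@H](O[Si](C)(C)C(C)(C)C)CCC2 | intermediate
13 | ion pair of the C8 aluminate enolate and the C6–C5–C10 allyl cation, C7 syn to C10 (not isolated) | C=C(O[Al-](C)(Oc1c(cc(Br)cc1C(C)(C)C)C(C)(C)C)Oc1c(cc(Br)cc1C(C)(C)C)C(C)(C)C)C/C=C1/CCC[C@@H](O[Si](C)(C)C(C)(C)C)[C+]1C | intermediate
14 | 1β-(tert-butyldimethylsilyloxy)-10β-methyl-Δ5-octalin-8-one; (8R,8aR)-8-(tert-butyldimethylsilyloxy)-8a-methyl-3,5,6,7,8,8a-hexahydronaphthalen-2(1H)-one | O=C1C[C@@]2(C)[C@H](O[Si](C)(C)C(C)(C)C)CCCC2=CC1 | intermediate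
15 | methyl bromoacetate | COC(=O)CBr | starting material
16 | lithium C8-O dienolate of 14 (C7=C8, C5=C6) (not isolated) | [Li]OC1C[C@@]2(C)[C@H](O[Si](C)(C)C(C)(C)C)CCCC2=CC=1 | intermediate
17 | methyl 2-[1β-(tert-butyldimethylsilyloxy)-10β-methyl-8-oxo-Δ5-octalin-7α-yl]acetate | O=C1C[C@@]2(C)[C@H](O[Si](C)(C)C(C)(C)C)CCCC2=C[C@H]1CC(=O)OC | intermediate
18 | lithium C8-O dienolate of 17 (not isolated) | [Li]OC1C[C@@]2(C)[C@H](O[Si](C)(C)C(C)(C)C)CCCC2=CC=1CC(=O)OC | intermediate
19 | methyl 2-[1β-(tert-butyldimethylsilyloxy)-10β-methyl-8-oxo-Δ5-octalin-7β-yl]acetate | O=C1C[C@@]2(C)[C@H](O[Si](C)(C)C(C)(C)C)CCCC2=C[C@@H]1CC(=O)OC | intermediate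
20 | methyl 2-[1β-(tert-butyldimethylsilyloxy)-8α-hydroxy-10β-methyl-Δ5-octalin-7β-yl]acetate | O[C@H]1C[C@@]2(C)[C@H](O[Si](C)(C)C(C)(C)C)CCCC2=C[C@@H]1CC(=O)OC | intermediate
21 | methyl 2-[1β-(tert-butyldimethylsilyloxy)-10β-methyl-8α-(triethylsilyloxy)-Δ5-octalin-7β-yl]acetate | CC[Si](CC)(CC)O[C@H]1C[C@@]2(C)[C@H](O[Si](C)(C)C(C)(C)C)CCCC2=C[C@@H]1CC(=O)OC | intermediate
22 | methyl 2-[1β-(tert-butyldimethylsilyloxy)-5α,6α-epoxy-10β-methyl-8α-(triethylsilyloxy)decalin-7β-yl]acetate | CC[Si](CC)(CC)O[C@H]1C[C@@]2(C)[C@H](O[Si](C)(C)C(C)(C)C)CCC[C@]2(O3)[C@@H]3[C@@H]1CC(=O)OC | intermediate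
23 | methyl 2-[1β-(tert-butyldimethylsilyloxy)-6α-hydroxy-10β-methyl-8α-(triethylsilyloxy)-Δ4-octalin-7β-yl]acetate | CC[Si](CC)(CC)O[C@H]1C[C@@]2(C)[C@H](O[Si](C)(C)C(C)(C)C)CCC=C2[C@@H](O)[C@@H]1CC(=O)OC | intermediate
24 | methyl 2-[1β,6α-bis(tert-butyldimethylsilyloxy)-10β-methyl-8α-(triethylsilyloxy)-Δ4-octalin-7β-yl]acetate | CC[Si](CC)(CC)O[C@H]1C[C@@]2(C)[C@H](O[Si](C)(C)C(C)(C)C)CCC=C2[C@@H](O[Si](C)(C)C(C)(C)C)[C@@H]1CC(=O)OC | intermediate
25 | 4α-boryl-5αH adduct of 24 (monoalkylborane, not isolated) | CC[Si](CC)(CC)O[C@H]1C[C@@]2(C)[C@H](O[Si](C)(C)C(C)(C)C)CC[C@@H](B)[C@@H]2[C@@H](O[Si](C)(C)C(C)(C)C)[C@@H]1CC(=O)OC | intermediate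
26 | methyl 2-[1β,6α-bis(tert-butyldimethylsilyloxy)-4α-hydroxy-10β-methyl-8α-(triethylsilyloxy)-5αH-decalin-7β-yl]acetate | CC[Si](CC)(CC)O[C@H]1C[C@@]2(C)[C@H](O[Si](C)(C)C(C)(C)C)CC[C@@H](O)[C@@H]2[C@@H](O[Si](C)(C)C(C)(C)C)[C@@H]1CC(=O)OC | intermediate
27 | dilithio derivative of 26: C4 lithium alkoxide and lithium ester enolate (not isolated) | CC[Si](CC)(CC)O[C@H]1C[C@@]2(C)[C@H](O[Si](C)(C)C(C)(C)C)CC[C@@H](O[Li])[C@@H]2[C@@H](O[Si](C)(C)C(C)(C)C)[C@@H]1C=C(O[Li])OC | intermediate
28 | Mannich base: C11-(dimethylaminomethyl) derivative of 26, C11 epimers (not isolated) | CC[Si](CC)(CC)O[C@H]1C[C@@]2(C)[C@H](O[Si](C)(C)C(C)(C)C)CC[C@@H](O)[C@@H]2[C@@H](O[Si](C)(C)C(C)(C)C)[C@@H]1C(CN(C)C)C(=O)OC | intermediate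
29 | trimethylammonium iodide (methiodide) of 28 (not isolated) | CC[Si](CC)(CC)O[C@H]1C[C@@]2(C)[C@H](O[Si](C)(C)C(C)(C)C)CC[C@@H](O)[C@@H]2[C@@H](O[Si](C)(C)C(C)(C)C)[C@@H]1C(C[N+](C)(C)C)C(=O)OC.[I-] | intermediate
30 | methyl 2-[1β,6α-bis(tert-butyldimethylsilyloxy)-4α-hydroxy-10β-methyl-8α-(triethylsilyloxy)-5αH-decalin-7β-yl]acrylate | CC[Si](CC)(CC)O[C@H]1C[C@@]2(C)[C@H](O[Si](C)(C)C(C)(C)C)CC[C@@H](O)[C@@H]2[C@@H](O[Si](C)(C)C(C)(C)C)[C@@H]1C(=C)C(=O)OC | intermediate
31 | methyl 2-[1β,6α-bis(tert-butyldimethylsilyloxy)-10β-methyl-4-oxo-8α-(triethylsilyloxy)-5αH-decalin-7β-yl]acrylate | CC[Si](CC)(CC)O[C@H]1C[C@@]2(C)[C@H](O[Si](C)(C)C(C)(C)C)CCC(=O)[C@@H]2[C@@H](O[Si](C)(C)C(C)(C)C)[C@@H]1C(=C)C(=O)OC | intermediate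
32 | methyl 2-[1β,6α-bis(tert-butyldimethylsilyloxy)-8α-hydroxy-10β-methyl-4-oxo-5αH-decalin-7β-yl]acrylate | O[C@H]1C[C@@]2(C)[C@H](O[Si](C)(C)C(C)(C)C)CCC(=O)[C@@H]2[C@@H](O[Si](C)(C)C(C)(C)C)[C@@H]1C(=C)C(=O)OC | intermediate
33 | ethyl 2-(hydroxymethyl)acrylate | C=C(CO)C(=O)OCC | starting material
34 | ethyl 2-[(tert-butyldimethylsilyloxy)methyl]acrylate | C=C(CO[Si](C)(C)C(C)(C)C)C(=O)OCC | intermediate
35 | 2-[(tert-butyldimethylsilyloxy)methyl]acrylic acid | C=C(CO[Si](C)(C)C(C)(C)C)C(=O)O | intermediate
36 | mixed anhydride of 35 with 2,4,6-trichlorobenzoic acid (not isolated) | C=C(CO[Si](C)(C)C(C)(C)C)C(=O)OC(=O)c1c(Cl)cc(Cl)cc1Cl | intermediate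
37 | tris(tert-butyldimethylsilyl) ether of the target (O1, O6 and side-chain O) | C=C(CO[Si](C)(C)C(C)(C)C)C(=O)O[C@H]1C[C@@]2(C)[C@H](O[Si](C)(C)C(C)(C)C)CCC(=O)[C@@H]2[C@@H](O[Si](C)(C)C(C)(C)C)[C@@H]1C(=C)C(=O)OC | intermediate
38 | CNP0144895.1: methyl 2-[1β,6α-dihydroxy-8α-{[2-(hydroxymethyl)acryloyl]oxy}-10β-methyl-4-oxo-5αH-decalin-7β-yl]acrylate | C=C(CO)C(=O)O[C@H]1C[C@@]2(C)[C@H](O)CCC(=O)[C@@H]2[C@@H](O)[C@@H]1C(=C)C(=O)OC | target

**Step count**

Total: 22 steps. Longest linear sequence: 20 steps (steps 1–18, 21 and 22); steps 19–20 make the acid partner.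

**Steps most likely to fail**

Step 7 (Proposed new method). After ionisation, proton loss from C7 may isomerise the substrate to the conjugated dienone; the cation rotamer with C7 anti to C10 cannot close the six-membered ring; hydride may migrate from C1; facial control at C10 may erode. The fallback uses known chemistry and builds the C9–C10 bond by a different rearrangement. It sets out from enal 7: reduction with NaBH4 (MeOH, 0 °C) gives the allylic alcohol [(R)-3-(tert-butyldimethylsilyloxy)-2-methylcyclohex-1-en-1-yl]methanol F1. A Johnson–Claisen rearrangement (MeC(OEt)3, cat. EtCO2H, 140 °C) forms C9–C10 on the face anti to the silyl ether and gives ethyl 2-[(1R,2R)-2-(tert-butyldimethylsilyloxy)-1-methyl-6-methylenecyclohexyl]acetate F2. Aminolysis (MeNH(OMe)·HCl, i-PrMgCl, THF, −20 °C) gives the Weinreb amide F3, and CH2=CHCH2MgBr (THF, −78 °C) gives the allyl ketone F4. Ring-closing metathesis with second-generation Grubbs catalyst RuCl2(=CHPh)(PCy3)(H2IMes) (CH2Cl2, 40 °C) joins the exocyclic C5 methylene to the allyl terminus, closes ring B and comes back to the route at 14.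

Step 6. Ring closure at the hindered carbinol may be slow and lose out to dehydrobromination, and the allylic C–O bond of the product may ionise in hot acetonitrile. The fallback makes the oxetane through a β-lactone and sets out from enal 7. A catalytic asymmetric ketene–aldehyde [2+2] cycloaddition (acetyl chloride, i-Pr2NEt, LiClO4, CH2Cl2/Et2O, −78 °C, with O-trimethylsilylquinidine or its pseudoenantiomer O-trimethylsilylquinine, whichever gives the 4S lactone) gives (S)-4-[(R)-3-(tert-butyldimethylsilyloxy)-2-methylcyclohex-1-en-1-yl]oxetan-2-one F5. Carbonyl methylenation with Cp2TiMe2 (PhMe, 70 °C, dark) comes back to the route at 12.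

Step 10. Facial selectivity in the ketone reduction may be insufficient (any axial 8β-alcohol would drain away as the cis-fused lactone), or the 8α-hydroxy ester may itself lactonise. The fallback reduces the carboxylate instead of the ester and sets out from 19. Neutral ester hydrolysis with Me3SnOH (ClCH2CH2Cl, 70 °C) gives the keto acid F6. Dissolving-metal reduction of its lithium carboxylate (Li, NH3, THF, −78 °C; NH4Cl), which can neither lactonise nor be reduced, gives the equatorial 8α-hydroxy acid F7 under thermodynamic control. Esterification with Me3SiCHN2 (MeOH/PhMe, 0 °C) comes back to the route at 20.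

**Further compounds**

F1 | step 7 | [(R)-3-(tert-butyldimethylsilyloxy)-2-methylcyclohex-1-en-1-yl]methanol | OCC1=C(C)[C@H](O[Si](C)(C)C(C)(C)C)CCC1
F2 | step 7 | ethyl 2-[(1R,2R)-2-(tert-butyldimethylsilyloxy)-1-methyl-6-methylenecyclohexyl]acetate | CCOC(=O)C[C@@]1(C)[C@H](O[Si](C)(C)C(C)(C)C)CCCC1=C
F3 | step 7 | 2-[(1R,2R)-2-(tert-butyldimethylsilyloxy)-1-methyl-6-methylenecyclohexyl]-N-methoxy-N-methylacetamide | CON(C)C(=O)C[C@@]1(C)[C@H](O[Si](C)(C)C(C)(C)C)CCCC1=C
F4 | step 7 | 1-[(1R,2R)-2-(tert-butyldimethylsilyloxy)-1-methyl-6-methylenecyclohexyl]pent-4-en-2-one | C=CCC(=O)C[C@@]1(C)[C@H](O[Si](C)(C)C(C)(C)C)CCCC1=C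
F5 | step 6 | (S)-4-[(R)-3-(tert-butyldimethylsilyloxy)-2-methylcyclohex-1-en-1-yl]oxetan-2-one | O=C1C[C@H](O1)C2=C(C)[C@H](O[Si](C)(C)C(C)(C)C)CCC2
F6 | step 10 | 2-[1β-(tert-butyldimethylsilyloxy)-10β-methyl-8-oxo-Δ5-octalin-7β-yl]acetic acid | O=C1C[C@@]2(C)[C@H](O[Si](C)(C)C(C)(C)C)CCCC2=C[C@@H]1CC(=O)O
F7 | step 10 | 2-[1β-(tert-butyldimethylsilyloxy)-8α-hydroxy-10β-methyl-Δ5-octalin-7β-yl]acetic acid | O[C@H]1C[C@@]2(C)[C@H](O[Si](C)(C)C(C)(C)C)CCCC2=C[C@@H]1CC(=O)O
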